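**Plan**

- Numbering: quinone ring C1(=O)–C2(furyl)=C3H–C4(=O)–C5H=C6H; furan O1, C2–H, C3 (side chain), C4–H, C5 (quinone).
- Retrosynthesis: the quinone is taken back to an O-silyl/O-methyl hydroquinone, whose ring is cut at C3–C4 and C6–C1 (and C1–C2). This gives a three-carbon alkenylcarbene ligand on chromium (C4, C5, C6), a terminal 2-furylalkyne (C2, C3) and one CO ligand (C1). The ester C–O bond, the furan C5–alkyne bond, the trisubstituted C=C (metathesis) and the carbinol–CH2 bond are then cut, back to furan-3-carbaldehyde.
- Enabling feature: a para-dioxygenated six-membered carbocycle with its only carbon substituent (the furan) next to one oxygen-bearing carbon and H on the other three ring carbons. This is the substitution pattern written by an alkenylcarbene + terminal alkyne + CO benzannulation.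
- Forward: the furan is bought; bromination, allylation, cross-metathesis, ethynylation and acylation give the chiral alkyne. The six-membered ring is built last from alkyne, carbene ligand and CO, then oxidised to the quinone.
- Stereochemistry: the single (R) centre comes from a reagent-controlled Brown allylboration (Ipc2B(allyl) from (−)-α-pinene, Re-face attack); no later step breaks a bond at that carbon.

Key step: step 7

**Route**

Step 1
Reactants: 1 furan-3-carbaldehyde
Product: 2 5-bromofuran-3-carbaldehyde
Conditions: Br2 (1.05 equiv), AlCl3 (2.2 equiv), CH2Cl2, 0 °C to rt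
Reagents that add atoms: bromine, BrBr
Why: Electrophilic aromatic bromination in which the AlCl3-bound formyl group deactivates the conjugated C2 position, so substitution should occur at the other α-carbon C5, whose σ-complex places no positive charge on the formyl-bearing carbon.

Step 2
Reactants: 2 5-bromofuran-3-carbaldehyde
Product: 3 (R)-1-(5-bromofuran-3-yl)but-3-en-1-ol
Conditions: (+)-Ipc2B(allyl) made from (−)-α-pinene (1.3 equiv, 1 M in pentane), Et2O, −78 °C; then 3 M NaOH, 30% H2O2, 0 °C to rt
Reagents that add atoms: (+)-B-allyldiisopinocampheylborane, C=CCB([C@H]1C[C@H]2C[C@@H]([C@@H]1C)C2(C)C)[C@H]1C[C@H]2C[C@@H]([C@@H]1C)C2(C)C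
Why: Brown asymmetric allylboration through a chair-like six-membered transition state, in which the isopinocampheyl groups of the (−)-α-pinene-derived reagent should direct allyl transfer to the Re face of the aldehyde and so set the (R) carbinol centre.

Step 3
Reactants: 3 (R)-1-(5-bromofuran-3-yl)but-3-en-1-ol
Product: 4 (R)-1-(5-bromofuran-3-yl)-4-methylpent-3-en-1-ol
Conditions: second-generation Grubbs catalyst RuCl2(=CHPh)(H2IMes)(PCy3) (5 mol %), 2-methyl-2-butene/CH2Cl2 (1:1), 40 °C, sealed tube
Reagents that add atoms: 2-methyl-2-butene, CC=C(C)C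
Why: Olefin cross-metathesis with excess 2-methyl-2-butene exchanges the terminal CH2 for an isopropylidene group, driven by loss of volatile propene, and touches neither the carbinol centre nor the bromofuran.

Step 4
Reactants: 4 (R)-1-(5-bromofuran-3-yl)-4-methylpent-3-en-1-ol
Product: 5 (R)-1-(5-ethynylfuran-3-yl)-4-methylpent-3-en-1-ol
Conditions: HC≡CMgBr (3 equiv), ZnBr2 (3.1 equiv), THF, 0 °C; then 4, Pd(PPh3)4 (5 mol %), rt to 45 °C; aq NH4Cl
Reagents that add atoms: ethynylmagnesium bromide, C#C[Mg]Br
Why: Negishi coupling, in which zerovalent palladium adds oxidatively to the furan C5–Br bond and the monozincated acetylene transfers the ethynyl group, should give the terminal alkyne directly while the zinc alkoxide of the free hydroxyl stays inert.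

Step 5
Reactants: 5 (R)-1-(5-ethynylfuran-3-yl)-4-methylpent-3-en-1-ol
Product: 6 (R)-1-(5-ethynylfuran-3-yl)-4-methylpent-3-en-1-yl 3-methylbutanoate
Conditions: 3-methylbutanoic anhydride (1.5 equiv), DMAP (0.1 equiv), Et3N (2 equiv), CH2Cl2, 0 °C to rt
Reagents that add atoms: 3-methylbutanoic anhydride, CC(C)CC(=O)OC(=O)CC(C)C
Why: DMAP-catalysed acyl transfer acylates the secondary alcohol on oxygen without breaking the carbinol C–O bond, so the (R) configuration is retained.

Step 6
Reactants: 7 (E)-(2-bromovinyl)trimethylsilane; 8 chromium hexacarbonyl Cr(CO)6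
Product: 11 pentacarbonyl[(E)-1-methoxy-3-(trimethylsilyl)prop-2-en-1-ylidene]chromium, via (E)-2-(trimethylsilyl)vinyllithium 9 (not isolated), via Li[(CO)5CrC(O)CH=CHSiMe3] 10 (not isolated)
Conditions: t-BuLi (2.0 equiv), Et2O, −78 °C; Cr(CO)6, Et2O, −78 °C to rt; then MeOTf, CH2Cl2, 0 °C
Reagents that add atoms: methyl trifluoromethanesulfonate, COS(=O)(=O)C(F)(F)F
Why: Fischer carbene synthesis, in which bromine–lithium exchange retains the E geometry, the vinyllithium adds to a CO ligand of Cr(CO)6 and the resulting acylchromate is methylated on oxygen.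

Step 7
Reactants: 6 (R)-1-(5-ethynylfuran-3-yl)-4-methylpent-3-en-1-yl 3-methylbutanoate; 11 pentacarbonyl[(E)-1-methoxy-3-(trimethylsilyl)prop-2-en-1-ylidene]chromium
Product: 14 (R)-1-{5-[5-methoxy-2-(trimethylsilyloxy)phenyl]furan-3-yl}-4-methylpent-3-en-1-yl 3-methylbutanoate, via dienone Cr(CO)3 complex 12 (not isolated), via arene Cr(CO)3 complex 13 (not isolated)
Conditions: 11 (1.5 equiv), THF (0.05 M), 50 °C, argon, 16 h; then air, rt
Reagents that add atoms: none
Why: Dötz benzannulation: loss of one CO from the zerovalent chromium carbene 11 lets the terminal alkyne of 6 insert into the Cr=C bond (carbene carbon C4 to alkyne C3–H), a CO ligand then inserts at the furyl-bearing alkyne carbon C2 to give a chromium-bound dienylketene, and the ketene carbon C1 closes onto the silyl-bearing vinyl terminus C6, so three ring carbons come from the carbene ligand, two from the alkyne and one from CO. The closest known reaction type is the benzannulation of alkenyl(alkoxy)carbene chromium complexes with terminal aryl alkynes, with β-silylvinyl complexes serving as stable stand-ins for the polymerisation-prone parent vinyl complex. The one new ring closes by a thermal 6π electrocyclisation of the metal-templated dienylketene, a six-membered closure between the ketene carbon and the vinyl β-carbon. The only new stereocentre, the silyl-bearing sp3 carbon C6 of dienone 12, is transient and uncontrolled, and is erased when silicon shifts from carbon to the adjacent carbonyl oxygen (1,3 C-to-O shift driven by aromatisation), which leaves H on C6 and delivers the phenol already silylated. The step needs phenol formation over cyclobutenone or alkyne-oligomer pathways (favoured by an alkenyl complex in THF at moderate temperature and by keeping 11 in excess) and silyl rather than hydrogen migration in 12 (an α-silyl ketone should move silicon to oxygen faster than it enolises). The regiochemistry of alkyne insertion is normally fixed by the H versus furyl size difference (furyl next to the CO-derived carbon), but either regioisomer would give the same quinone in step 8 because the carbene-derived half of the ring is unsubstituted; the (R) ester centre is remote and untouched.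

Step 8
Reactants: 14 (R)-1-{5-[5-methoxy-2-(trimethylsilyloxy)phenyl]furan-3-yl}-4-methylpent-3-en-1-yl 3-methylbutanoate
Product: 15 (R)-1-[5-(3,6-dioxocyclohexa-1,4-dien-1-yl)furan-3-yl]-4-methylpent-3-en-1-yl 3-methylbutanoate
Conditions: (NH4)2Ce(NO3)6 (2.5 equiv), MeCN/H2O (4:1), 0 °C, 15 min
Reagents that add atoms: water, O
Why: Oxidative demethylation/desilylation of a para-dioxygenated arene by tetravalent cerium (single-electron oxidation, water attack at the methoxy-bearing carbon, loss of methanol and of the labile silyl group) should give the 1,4-benzoquinone, the most easily oxidised site being the hydroquinone ether ring and the stereocentre not being involved.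

**Compound list**

(CO ligands are drawn as Cr=C=O; a dot-separated Cr(CO)3 unit is π-bound to the six-membered ring.)

1 | furan-3-carbaldehyde | O=Cc1ccoc1 | starting material
2 | 5-bromofuran-3-carbaldehyde | O=Cc1coc(Br)c1 | intermediate
3 | (R)-1-(5-bromofuran-3-yl)but-3-en-1-ol | C=CC[C@@H](O)c1coc(Br)c1 | intermediate
4 | (R)-1-(5-bromofuran-3-yl)-4-methylpent-3-en-1-ol | CC(C)=CC[C@@H](O)c1coc(Br)c1 | intermediate
5 | (R)-1-(5-ethynylfuran-3-yl)-4-methylpent-3-en-1-ol | CC(C)=CC[C@@H](O)c1coc(C#C)c1 | intermediate
6 | (R)-1-(5-ethynylfuran-3-yl)-4-methylpent-3-en-1-yl 3-methylbutanoate | CC(C)=CC[C@@H](OC(=O)CC(C)C)c1coc(C#C)c1 | intermediate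
7 | (E)-(2-bromovinyl)trimethylsilane | C[Si](C)(C)/C=C/Br | starting material
8 | chromium hexacarbonyl Cr(CO)6 | O=C=[Cr](=C=O)(=C=O)(=C=O)(=C=O)=C=O | starting material
9 | (E)-2-(trimethylsilyl)vinyllithium | [Li]/C=C/[Si](C)(C)C | intermediate (not isolated)
10 | lithium pentacarbonyl[(E)-1-oxido-3-(trimethylsilyl)prop-2-en-1-ylidene]chromate Li[(CO)5CrC(O)CH=CHSiMe3] | [Li+].[O-]C(/C=C/[Si](C)(C)C)=[Cr](=C=O)(=C=O)(=C=O)(=C=O)=C=O | intermediate (not isolated)
11 | pentacarbonyl[(E)-1-methoxy-3-(trimethylsilyl)prop-2-en-1-ylidene]chromium (CO)5Cr=C(OMe)CH=CHSiMe3 | COC(/C=C/[Si](C)(C)C)=[Cr](=C=O)(=C=O)(=C=O)(=C=O)=C=O | intermediate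
12 | Cr(CO)3 complex of (R)-1-{5-[3-methoxy-6-oxo-5-(trimethylsilyl)cyclohexa-1,3-dien-1-yl]furan-3-yl}-4-methylpent-3-en-1-yl 3-methylbutanoate (silyl-bearing ring carbon of either configuration) | CC(C)=CC[C@@H](OC(=O)CC(C)C)c1coc(C2=CC(OC)=CC([Si](C)(C)C)C2=O)c1.O=C=[Cr](=C=O)=C=O | intermediate (not isolated)
13 | η6-arene Cr(CO)3 complex of compound 14 | CC(C)=CC[C@@H](OC(=O)CC(C)C)c1coc(-c2cc(OC)ccc2O[Si](C)(C)C)c1.O=C=[Cr](=C=O)=C=O | intermediate (not isolated)
14 | (R)-1-{5-[5-methoxy-2-(trimethylsilyloxy)phenyl]furan-3-yl}-4-methylpent-3-en-1-yl 3-methylbutanoate | CC(C)=CC[C@@H](OC(=O)CC(C)C)c1coc(-c2cc(OC)ccc2O[Si](C)(C)C)c1 | intermediate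
15 | (R)-1-[5-(3,6-dioxocyclohexa-1,4-dien-1-yl)furan-3-yl]-4-methylpent-3-en-1-yl 3-methylbutanoate (CNP0219765.1) | CC(C)=CC[C@@H](OC(=O)CC(C)C)c1coc(C2=CC(=O)C=CC2=O)c1 | target

**Step count and risks**

Total steps: 8. Longest linear sequence: 7 steps (steps 1, 2, 3, 4, 5, 7 and 8 from furan-3-carbaldehyde); step 6 is a one-step side branch.

Steps most likely to fail:

1. Step 7. The terminal heteroaryl alkyne may oligomerise or be taken up twice at chromium, the carbene complex may decompose before alkyne uptake, or hydrogen instead of silicon may migrate in the dienone and leave silicon on the ring. The fallback buys the six-membered ring instead of building it; it sets out from 4 and comes back at 15. Compound 4 is acylated (3-methylbutanoic anhydride, DMAP, Et3N, CH2Cl2) to (R)-1-(5-bromofuran-3-yl)-4-methylpent-3-en-1-yl 3-methylbutanoate F1. Suzuki–Miyaura coupling of F1 with (2,5-dimethoxyphenyl)boronic acid (Pd(PPh3)4, CsF, DME, 80 °C) should give (R)-1-[5-(2,5-dimethoxyphenyl)furan-3-yl]-4-methylpent-3-en-1-yl 3-methylbutanoate F2. Oxidative demethylation of F2 with (NH4)2Ce(NO3)6 in MeCN/H2O at 0 °C then gives 15.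

2. Step 8. The one-electron oxidant may over-oxidise the electron-rich furan, or the acidic medium may ionise the furylic C–O bond, with erosion of configuration or solvolysis of the ester. The fallback replaces the cerium oxidation by a two-electron hypervalent-iodine dearomatisation through a quinone monoketal; it sets out from 14 and comes back at 15. Desilylation of 14 (Bu4NF/AcOH, THF, 0 °C) should give (R)-1-[5-(2-hydroxy-5-methoxyphenyl)furan-3-yl]-4-methylpent-3-en-1-yl 3-methylbutanoate F3. Treatment with PhI(OAc)2 in MeOH at 0 °C should give (R)-1-[5-(3,3-dimethoxy-6-oxocyclohexa-1,4-dien-1-yl)furan-3-yl]-4-methylpent-3-en-1-yl 3-methylbutanoate F4. Mild hydrolysis of the ketal (aqueous oxalic acid, THF, rt) then gives 15.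

3. Step 4. The terminal C–H of the product may be metalated and coupled a second time to give a diarylacetylene, and the unprotected 2-ethynylfuran may degrade on palladium on warming. The fallback uses a silyl-masked alkyne; it sets out from 4 and comes back at 5. Sonogashira coupling of 4 with trimethylsilylacetylene (PdCl2(PPh3)2, CuI, i-Pr2NH, THF, rt) should give (R)-4-methyl-1-{5-[(trimethylsilyl)ethynyl]furan-3-yl}pent-3-en-1-ol F5. Protodesilylation (K2CO3, MeOH, 0 °C) then gives 5.

Further compounds
F1 | step 7 | (R)-1-(5-bromofuran-3-yl)-4-methylpent-3-en-1-yl 3-methylbutanoate | CC(C)=CC[C@@H](OC(=O)CC(C)C)c1coc(Br)c1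
F2 | step 7 | (R)-1-[5-(2,5-dimethoxyphenyl)furan-3-yl]-4-methylpent-3-en-1-yl 3-methylbutanoate | CC(C)=CC[C@@H](OC(=O)CC(C)C)c1coc(-c2cc(OC)ccc2OC)c1
F3 | step 8 | (R)-1-[5-(2-hydroxy-5-methoxyphenyl)furan-3-yl]-4-methylpent-3-en-1-yl 3-methylbutanoate | CC(C)=CC[C@@H](OC(=O)CC(C)C)c1coc(-c2cc(OC)ccc2O)c1
F4 | step 8 | (R)-1-[5-(3,3-dimethoxy-6-oxocyclohexa-1,4-dien-1-yl)furan-3-yl]-4-methylpent-3-en-1-yl 3-methylbutanoate | CC(C)=CC[C@@H](OC(=O)CC(C)C)c1coc(C2=CC(OC)(OC)C=CC2=O)c1
F5 | step 4 | (R)-4-methyl-1-{5-[(trimethylsilyl)ethynyl]furan-3-yl}pent-3-en-1-ol | CC(C)=CC[C@@H](O)c1coc(C#C[Si](C)(C)C)c1
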